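**Strategy.** Everything rests on the C7–C8 bond of the tridecane chain (C1 = benzylic carbon), a CH2–CH2 link that four methylenes (C3–C6) separate from the C2 acetoxy stereocentre and five (C9–C13) from the terminal hydroxyl oxygen. This remoteness from every functional group and from the benzene ring is exploited: the bond is made as a C7=C8 olefin by cross-metathesis of two unhindered terminal alkenes, the (R)-1-aryloct-7-en-2-yl acetate (phenol as benzyl ether) and unprotected hept-6-en-1-ol, joining both halves with all functionality in place. The olefin is a traceless handle, because the final hydrogenation saturates it while freeing the phenol.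

Key step: step 4

Assumption: 1, 3 and 8 are taken as commercial; 9 is expected as an E/Z mixture and is drawn and named as the E isomer, the Z isomer being carried along to the same product in step 5.

Step 1
Reactants: 1 3-bromo-5-methoxyphenol
Product: 2 1-(benzyloxy)-3-bromo-5-methoxybenzene
Conditions: BnBr (1.1 equiv), K2CO3 (1.5 equiv), acetone, reflux
Reagents that add atoms: benzyl bromide, BrCc1ccccc1
Why: Williamson ether synthesis: the phenoxide formed with K2CO3 displaces bromide from benzyl bromide by SN2, and the aryl bromide does not react under these conditions.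

Step 2
Reactants: 3 rac-2-(hex-5-en-1-yl)oxirane (racemic 1,2-epoxyoct-7-ene)
Product: 4 (R)-2-(hex-5-en-1-yl)oxirane
Conditions: (R,R)-(salen)Co(III)OAc (0.5 mol%), H2O (0.55 equiv), THF (minimal), 0 °C → rt; distillation from the diol
Reagents that add atoms: none
Why: Jacobsen hydrolytic kinetic resolution: the (R,R)-Co(salen) catalyst should hydrate the (S)-epoxide much faster than the (R)-epoxide, so that at slightly more than half conversion the remaining (R)-4 is highly enriched; this catalyst-controlled step sets the only stereocentre of the target.

Step 3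
Reactants: 2 1-(benzyloxy)-3-bromo-5-methoxybenzene; 4 (R)-2-(hex-5-en-1-yl)oxirane
Product: 7 (R)-1-[3-(benzyloxy)-5-methoxyphenyl]oct-7-en-2-yl acetate, via arylmagnesium bromide 5 (not isolated), via bromomagnesium alkoxide 6 (not isolated)
Conditions: 2 (1.3 equiv), Mg, I2 (cat.), THF, 50 °C; CuI (10 mol%), 4, −30 → 0 °C; then Ac2O (4 equiv), DMAP (cat.), 0 °C → rt
Reagents that add atoms: acetic anhydride, CC(=O)OC(C)=O
Why: Copper-catalysed Grignard opening of a terminal epoxide (SN2 at the unsubstituted carbon, so the C–O stereocentre of 4 is carried over unchanged as the (R)-carbinol) followed by O-acetylation of the bromomagnesium alkoxide in the same flask, in which the excess anhydride also destroys the surplus Grignard reagent.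

Step 4
Reactants: 7 (R)-1-[3-(benzyloxy)-5-methoxyphenyl]oct-7-en-2-yl acetate; 8 hept-6-en-1-ol
Product: 9 (2R,7E)-1-[3-(benzyloxy)-5-methoxyphenyl]-13-hydroxytridec-7-en-2-yl acetate
Conditions: 8 (4 equiv), Grubbs II (5 mol%), 1,4-benzoquinone (10 mol%), CH2Cl2, 40 °C, Ar purge
Reagents that add atoms: none
Why: Olefin cross-metathesis by the Chauvin mechanism: the Ru alkylidene formed from one terminal alkene undergoes [2+2] cycloaddition with the other, and cycloreversion of the ruthenacyclobutane releases ethene and joins C7 to C8 as a 1,2-disubstituted olefin. The closest known reaction type is the Grubbs II cross-metathesis of two unhindered monosubstituted (type I) alkenes that carry remote esters and free alcohols. No ring is closed and no stereocentre is formed; the C2 centre is four methylenes away and is not touched, and the E/Z ratio is irrelevant because step 5 saturates the olefin. The step needs cross- over homo-selectivity, which the substrate cannot supply by itself, so it is secured by four equivalents of the cheap alcohol 8, by removal of ethene and by the reversibility of the process, which returns the homodimer of 7 to the productive cycle. It also needs the double bonds to stay in place: both alkenes lie at least four CH2 groups from any heteroatom, so no chelate slows the catalyst, and benzoquinone is added to quench Ru hydrides that would cause chain walking and chain-length scrambling.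

Step 5
Reactants: 9 (2R,7E)-1-[3-(benzyloxy)-5-methoxyphenyl]-13-hydroxytridec-7-en-2-yl acetate
Product: 10 (R)-13-hydroxy-1-(3-hydroxy-5-methoxyphenyl)tridecan-2-yl acetate
Conditions: H2 (1 atm), 10% Pd/C, EtOAc, rt
Reagents that add atoms: none
Why: Heterogeneous catalytic hydrogenation saturates the C7=C8 olefin (both geometric isomers converge) and hydrogenolyses the aryl benzyl ether in the same operation, while the homobenzylic acetate, the methyl ether and the C2 stereocentre are not affected.

**Compound list**

1 | 3-bromo-5-methoxyphenol | COc1cc(O)cc(Br)c1 | starting material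
2 | 1-(benzyloxy)-3-bromo-5-methoxybenzene | COc1cc(OCc2ccccc2)cc(Br)c1 | intermediate
3 | rac-2-(hex-5-en-1-yl)oxirane | C=CCCCCC1CO1 | starting material
4 | (R)-2-(hex-5-en-1-yl)oxirane | C=CCCCC[C@@H]1CO1 | intermediate
5 | [3-(benzyloxy)-5-methoxyphenyl]magnesium bromide (not isolated) | COc1cc(OCc2ccccc2)cc([Mg]Br)c1 | intermediate
6 | bromomagnesium (R)-1-[3-(benzyloxy)-5-methoxyphenyl]oct-7-en-2-olate (not isolated) | COc1cc(OCc2ccccc2)cc(C[C@@H](CCCCC=C)O[Mg]Br)c1 | intermediate
7 | (R)-1-[3-(benzyloxy)-5-methoxyphenyl]oct-7-en-2-yl acetate | COc1cc(OCc2ccccc2)cc(C[C@@H](CCCCC=C)OC(C)=O)c1 | intermediate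
8 | hept-6-en-1-ol | C=CCCCCCO | starting material
9 | (2R,7E)-1-[3-(benzyloxy)-5-methoxyphenyl]-13-hydroxytridec-7-en-2-yl acetate (Z isomer carried along) | COc1cc(OCc2ccccc2)cc(C[C@@H](CCCC/C=C/CCCCCO)OC(C)=O)c1 | intermediate
10 | (R)-13-hydroxy-1-(3-hydroxy-5-methoxyphenyl)tridecan-2-yl acetate | COc1cc(O)cc(C[C@@H](CCCCCCCCCCCO)OC(C)=O)c1 | target

**Step count:** 5 steps in total. Longest linear sequence: 4 steps (steps 1, 3, 4, 5 from 1, or steps 2, 3, 4, 5 from 3).

**Steps most likely to fail**

Step 4. What may go wrong: statistical homodimerisation of 7, and Ru-hydride-mediated migration of the terminal double bonds before metathesis, which would give chain-shortened homologues that can no longer be separated after step 5. The fallback is a Wittig olefination across the same C7–C8 bond; it sets out from 7 and comes back to the route at 10. Compound 7 is dihydroxylated and cleaved in one flask (OsO4 cat., NaIO4, 2,6-lutidine, dioxane/H2O) through the diol (2R)-1-[3-(benzyloxy)-5-methoxyphenyl]-7,8-dihydroxyoctan-2-yl acetate F1 (not isolated) to the aldehyde (R)-1-[3-(benzyloxy)-5-methoxyphenyl]-7-oxoheptan-2-yl acetate F2. Commercial benzyl 6-bromohexyl ether and PPh3 (MeCN, reflux) give [6-(benzyloxy)hexyl]triphenylphosphonium bromide F3, which NaHMDS (THF, −78 °C) converts into the ylide [6-(benzyloxy)hexylidene]triphenylphosphorane F4 (not isolated). Addition of F2 at −78 °C should give (2R,7Z)-13-(benzyloxy)-1-[3-(benzyloxy)-5-methoxyphenyl]tridec-7-en-2-yl acetate F5, because the non-stabilised ylide reacts with the aldehyde far faster than with the acetate. Hydrogenation of F5 under the conditions of step 5 saturates the olefin, removes both benzyl ethers and gives 10.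

Step 3. What may go wrong: Wurtz-type homocoupling during formation of the Grignard reagent, opening of the epoxide by magnesium bromide to the bromohydrin in place of arylation, and incomplete acylation of the magnesium alkoxide when the surplus Grignard reagent consumes the anhydride. The fallback replaces the copper-catalysed Grignard reaction by a Lewis-acid-promoted aryllithium opening and separates the acetylation; it sets out from 2 and 4 and comes back to the route at 7. Bromine–lithium exchange on 2 (n-BuLi, THF, −78 °C) gives [3-(benzyloxy)-5-methoxyphenyl]lithium F6 (not isolated). Addition of 4 and BF3·OEt2 at −78 °C should open the activated epoxide at its terminal carbon and give, after quenching with aqueous NH4Cl, the isolated alcohol (R)-1-[3-(benzyloxy)-5-methoxyphenyl]oct-7-en-2-ol F7. After purification, F7 is acetylated (Ac2O, pyridine, DMAP, CH2Cl2, rt) to 7.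

Step 5. What may go wrong: stalling of the benzyl ether hydrogenolysis on palladium poisoned by ruthenium residues from step 4, so that the olefin is saturated but the phenol stays masked, and slow acetyl transfer on prolonged exposure to the catalyst. The fallback avoids catalytic hydrogenation altogether; it sets out from 9 and comes back to the route at 10. Diimide generated from 2-nitrobenzenesulfonylhydrazide and Et3N (CH2Cl2, rt) should saturate the C7=C8 bond and give (R)-1-[3-(benzyloxy)-5-methoxyphenyl]-13-hydroxytridecan-2-yl acetate F8. BCl3 with pentamethylbenzene as cation scavenger (CH2Cl2, −78 °C) should then cleave the aryl benzyl ether without touching the methyl ether or the acetate and give 10.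

**Further compounds**

F1 | step 4 | (2R)-1-[3-(benzyloxy)-5-methoxyphenyl]-7,8-dihydroxyoctan-2-yl acetate (C7 epimers, not isolated) | COc1cc(OCc2ccccc2)cc(C[C@@H](CCCCC(O)CO)OC(C)=O)c1
F2 | step 4 | (R)-1-[3-(benzyloxy)-5-methoxyphenyl]-7-oxoheptan-2-yl acetate | COc1cc(OCc2ccccc2)cc(C[C@@H](CCCCC=O)OC(C)=O)c1
F3 | step 4 | [6-(benzyloxy)hexyl]triphenylphosphonium bromide | [Br-].C(CCCCCOCc1ccccc1)[P+](c1ccccc1)(c1ccccc1)c1ccccc1
F4 | step 4 | [6-(benzyloxy)hexylidene]triphenylphosphorane (not isolated) | C(CCCCCOCc1ccccc1)=P(c1ccccc1)(c1ccccc1)c1ccccc1
F5 | step 4 | (2R,7Z)-13-(benzyloxy)-1-[3-(benzyloxy)-5-methoxyphenyl]tridec-7-en-2-yl acetate | COc1cc(OCc2ccccc2)cc(C[C@@H](CCCC/C=C\CCCCCOCc2ccccc2)OC(C)=O)c1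
F6 | step 3 | [3-(benzyloxy)-5-methoxyphenyl]lithium (not isolated) | COc1cc(OCc2ccccc2)cc([Li])c1
F7 | step 3 | (R)-1-[3-(benzyloxy)-5-methoxyphenyl]oct-7-en-2-ol | COc1cc(OCc2ccccc2)cc(C[C@@H](CCCCC=C)O)c1
F8 | step 5 | (R)-1-[3-(benzyloxy)-5-methoxyphenyl]-13-hydroxytridecan-2-yl acetate | COc1cc(OCc2ccccc2)cc(C[C@@H](CCCCCCCCCCCO)OC(C)=O)c1
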